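# Fragransin B1 by thiocarbonyl ylide cycloaddition to a γ-aryl butenolide: proposed route

## Analysis of the target

Fragransin B1 (16) is a 2,5-diaryl-3,4-dimethyltetrahydrofuran lignan. It has one oxolane ring (O1, C2–C5) in which every carbon is a stereocentre, with a 4-hydroxy-3,5-dimethoxyphenyl group on C2 and on C5 and a methyl group on C3 and on C4. Read from the SMILES, the two aryl groups lie on one face of the ring and the two methyl groups on the other: 2,3-trans, 3,4-cis, 4,5-trans. Because the two aryl groups are identical, a mirror plane passes through O1 and the midpoint of the C3–C4 bond. The compound is therefore meso, (2R,3R,4S,5S), and only relative configuration has to be controlled. The sensitive sites are the two free, electron-rich phenols (easily oxidised) and the two benzylic C–O bonds of the ring. These bonds ionise under acid (epimerisation, ring opening, closure to aryltetralins) and can be hydrogenolysed. The difficulty is the relative configuration, not the skeleton: the cis methyl pair is the less stable arrangement, C3 and C4 cannot be corrected by epimerisation once they are in the ring, and both aryl groups must sit on the face opposite to the methyls. The plan rests on the fact that C3–CH3 and C4–CH3, being cis, can be tied through one sulfur atom into a thiolane cis-fused to C3–C4. That thiolane is the [3+2] adduct of the parent thiocarbonyl ylide with the C3=C4 bond of a 5-aryl butenolide, whose aryl-bearing sp3 carbon (the later C5) steers the dipole to the opposite face and whose carbonyl carbon (the later C2) remains as the handle for the second aryl group.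

## Retrosynthetic reasoning

**16 from 15.** The last bond cut is the O–CH2Ph bond on one phenol. Only the aryl group that travels through the fluoride, nickel, hydride and Lewis acid steps needs protection. A benzyl ether tolerates all of these and is removed without acid. Its removal restores the mirror plane, so racemic 15 converges on meso 16.

**15 from 12 and 13.** The C2–aryl bond is cut. It is cut here and not at C5 because C2 in 12 is at the lactol oxidation level and ionises to the oxocarbenium ion 14, while 13 is nucleophilic at the carbon para to its hydroxyl (both ortho positions are blocked by methoxy groups). The forward reaction has to bring the arene to the face of 14 opposite the adjacent C3 methyl. This gives the 2,3-trans relationship, with the three other centres already in place.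

**12 from 11.** This is a change of oxidation state at C2 only. The lactone was needed earlier as the activating group of the dipolarophile. The forward reduction must stop at the hemiacetal.

**11 from 10.** The six C–H bonds that complete the two methyl groups are traced back to the two C–S bonds of a thiolane. The gain is that two methyl groups, which would otherwise need two separate stereoselective C–C bond formations, become one ring whose cis fusion is fixed by its mode of formation. The forward step must cleave C–S without touching the lactone, the benzyl ether or the benzylic lactone C–O bond.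

**10 from 7 and 8, by way of 9 (key disconnection).** The bonds C3a–C4 and C6a–C6 of 10 are cut; they are the two future C–CH3 bonds of the target. They are chosen over a ring C–O or a C–aryl bond because they lie cis on one face of the lactone, which is what a suprafacial cycloaddition to a ring alkene delivers. The dipole 9 is symmetric, so no regiochemical question arises, and 8 is a stable source that releases 9 under fluoride. The forward reaction has to add anti to the aryl group of 7 and has to outrun base-induced isomerisation of 7.

**7 from 5, by way of 6.** The lactone C–O bond and the ring alkene are traced back to a γ-hydroxy alkynoate. Syn semi-reduction gives the Z-enoate 6, in which the hydroxyl and ester are held cis and close the ring.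

**5 from 2 and 3, by way of 4.** The C–C bond between the carbinol carbon and the alkyne is cut. Acetylide addition to the aldehyde brings in all four lactone carbons at the right oxidation level. No stereocontrol is needed because the target is meso.

**2 from 1.** The phenol O–benzyl bond is cut, leaving commercial 1.

## Alternatives that were turned down

**Alternative 1:** A [4+1] annulation that cuts C2–C3 and O1–C2 of the ring. In the forward step the benzylic ylide from sulfonium salt A3 would add to the β-carbon of tiglyl aryl ketone A2. The enolate oxygen would then displace the neutral sulfide to close the 2,3-dihydrofuran A1 (2,3-trans).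
- For: it is more convergent and shorter than the chosen route. Both aryl groups and both methyl carbons are assembled in one step from two simple syringyl pieces.
- Against, chemoselectivity: ylides of this type with enones normally close on carbon (cyclopropane) or attack the carbonyl (epoxide), and A2 is a hindered, α,β-disubstituted acceptor.
- Against, stereochemistry: A1 still has a tetrasubstituted enol ether at C4=C5. Syn delivery of hydrogen puts the C4 methyl and the C5 aryl on the same face (4,5-cis), the opposite of the target. The C2 aryl and C3 methyl shield opposite faces, so facial selectivity would be weak.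
- Repair would need acid equilibration at a benzylic ring carbon of a substrate prone to ring opening.
- Comparison: the chosen route is longer, but every stereochemical relationship is set kinetically by an identifiable control element.

**Alternative 2:** Both C–aryl bonds are cut at once. The meso diacid A5, obtained by oxidative cleavage of the exo,exo-dimethyl oxanorbornene A6, would be arylated twice with aryl bromide A7. The conditions would be visible light with Ir[dF(CF3)ppy]2(dtbbpy)PF6, NiCl2(dme) and 4,4'-di-tert-butyl-2,2'-bipyridine. The product is the bis(benzyl ether) A4.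
- For: on use of the target's symmetry and on convergence this plan is stronger than the chosen one. The rigid bicycle fixes the cis-dimethyl unit, no differentiated protection is needed, and both aryl groups arrive in one operation.
- Against: each C–aryl bond forms from a planar α-alkoxy radical, so the configuration that A6 provides at C2 and C5 is erased. It must be set twice, independently, by approach trans to the neighbouring methyl.
- Against: the trialkoxy-substituted A7 is a sluggish partner for oxidative addition at nickel. Mono-arylation and protodecarboxylation compete in a twofold coupling.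
- Against: A5 itself needs about five steps (cycloaddition, reduction, deoxygenation of two carbinols, cleavage).
- Comparison: the chosen route offers polar, substrate-controlled bond formation at both benzylic carbons, one of them fixed before the key step.

**Alternative 3:** An oxidative radical annulation that cuts C3–C4 and O1–C5. Mn(OAc)3 with Cu(OAc)2 would oxidise β-keto ester A9 to a radical that adds to propenylarene A10. The benzylic cation formed on further oxidation would be captured by the ketone oxygen to give dihydrofuran ester A8 (4,5-trans).
- For: it is very short to a fully substituted ring. Regiochemistry is secured by benzylic stabilisation, and both partners are one or two steps from syringaldehyde derivatives.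
- Against: A8 carries an ester where a methyl is needed. Reduction to CH3 takes about three steps on a push-pull alkene that resists reduction.
- Against: the C2=C3 bond must then be saturated. Syn hydrogenation places the C2 aryl cis to the C3 substituent (2,3-cis), again the wrong relationship, so an acid epimerisation would be required.
- Against: the trivalent manganese oxidant is not innocent toward electron-rich arenes.
- Comparison: after its key step this route needs more steps and more stereochemical repair than the chosen one, in which both methyls arrive at the correct oxidation level and configuration in one event.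

Key step: step 4

## Route

Remark on the chemistry: the target is meso, so all chiral intermediates are carried as racemates. Names carry the prefix rac with the descriptors of the enantiomer shown in the SMILES.

Step 1
Reactants: 1 syringaldehyde (4-hydroxy-3,5-dimethoxybenzaldehyde)
Product: 2 4-(benzyloxy)-3,5-dimethoxybenzaldehyde
Conditions: BnBr, K2CO3, DMF, 60 °C
Reagents that add atoms: benzyl bromide, BrCc1ccccc1
Why: Williamson ether synthesis on a phenol acidified by the para formyl group; benzyl is chosen because it should survive fluoride, Ni2B, i-Bu2AlH and BF3·OEt2, whereas a silyl ether would be lost to CsF in step 4.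

Step 2
Reactants: 2 4-(benzyloxy)-3,5-dimethoxybenzaldehyde; 3 ethyl propiolate
Product: 5 rac-ethyl 4-[4-(benzyloxy)-3,5-dimethoxyphenyl]-4-hydroxybut-2-ynoate, via ethyl lithiopropiolate 4 (not isolated)
Conditions: n-BuLi, THF, −78 °C; then 2, −78 °C; AcOH quench
Reagents that add atoms: none
Why: 1,2-addition of a lithium acetylide to an aldehyde; the acetylide 4 is formed and used below −70 °C to avoid self-condensation, and the racemic carbinol is sufficient because the target is meso.

Step 3
Reactants: 5 rac-ethyl 4-[4-(benzyloxy)-3,5-dimethoxyphenyl]-4-hydroxybut-2-ynoate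
Product: 7 rac-5-[4-(benzyloxy)-3,5-dimethoxyphenyl]furan-2(5H)-one, via Z-hydroxy enoate 6 (not isolated)
Conditions: H2 (1 atm), Pd/CaCO3 poisoned with Pb(OAc)2, quinoline, EtOAc, rt; then PPTS (cat.), rt
Reagents that add atoms: none
Why: Syn semi-hydrogenation of the alkyne on the poisoned palladium catalyst gives the Z-enoate 6, whose cis hydroxyl and ester close the five-membered lactone by intramolecular acyl substitution with loss of ethanol; the poisoned catalyst should leave the benzyl ether and the benzylic carbinol C–O bond untouched.

Step 4
Reactants: 7 rac-5-[4-(benzyloxy)-3,5-dimethoxyphenyl]furan-2(5H)-one; 8 chloromethyl trimethylsilylmethyl sulfide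
Product: 10 rac-(3R,3aR,6aS)-3-[4-(benzyloxy)-3,5-dimethoxyphenyl]-3a,4,6,6a-tetrahydro-1H,3H-thieno[3,4-c]furan-1-one, via thiocarbonyl ylide 9 (not isolated)
Conditions: 8 (slow addition, excess), CsF, MeCN, rt
Reagents that add atoms: none
Why: Fluoride attacks the silicon of 8 and chloride leaves in a 1,3-elimination, which releases the parent thiocarbonyl ylide 9 at low stationary concentration. 9 is an electron-rich dipole that should add to the electron-poor C3=C4 bond of 7 in a concerted, suprafacial [3+2] cycloaddition; the closest known reaction type is the cycloaddition of thiocarbonyl ylides to α,β-unsaturated esters and lactones. The thiolane ring is closed by the cycloaddition itself, both new C–C bonds (C3a–C4 and C6a–C6) forming in the same event, so no separate cyclisation is involved. The mutual cis relationship of the new stereocentres C3a and C6a follows from suprafacial addition to an alkene held in a five-membered ring, which allows only a cis fusion. Their relationship to C3 is set by substrate control: the aryl group on the sp3 carbon next to the alkene blocks one face of the nearly flat butenolide, so the dipole should approach from the other face and place both CH2 groups trans to the aryl. No regiochemical issue exists because the dipole is symmetric. The step needs chemoselectivity for cycloaddition over fluoride-induced γ-deprotonation of 7 and over self-reaction of 9; the strained, conjugated lactone alkene is a reactive dipolarophile, and slow addition of excess 8 keeps the dipole concentration low.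

Step 5
Reactants: 10 rac-(3R,3aR,6aS)-3-[4-(benzyloxy)-3,5-dimethoxyphenyl]-3a,4,6,6a-tetrahydro-1H,3H-thieno[3,4-c]furan-1-one
Product: 11 rac-(3S,4R,5R)-5-[4-(benzyloxy)-3,5-dimethoxyphenyl]-3,4-dimethyldihydrofuran-2(3H)-one
Conditions: NiCl2·6H2O, NaBH4, MeOH/THF, 0 °C
Reagents that add atoms: none
Why: Reductive desulfurisation with Ni2B formed in the flask replaces both C–S bonds by C–H without touching the carbon stereocentres, so the cis-fused thiolane becomes the cis methyl pair trans to the aryl group; low temperature and short contact should spare the lactone and the benzyl ether.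

Step 6
Reactants: 11 rac-(3S,4R,5R)-5-[4-(benzyloxy)-3,5-dimethoxyphenyl]-3,4-dimethyldihydrofuran-2(3H)-one
Product: 12 rac-(3S,4R,5R)-5-[4-(benzyloxy)-3,5-dimethoxyphenyl]-3,4-dimethyltetrahydrofuran-2-ol (mixture of anomers)
Conditions: i-Bu2AlH (DIBAL-H), CH2Cl2, −78 °C; aq. KNaC4H4O6 work-up
Reagents that add atoms: none
Why: Partial reduction of a lactone; the tetrahedral aluminium hemiacetal is stable at −78 °C and collapses to the lactol only on work-up, which prevents over-reduction to the diol, and the anomeric mixture is of no consequence for the next step.

Step 7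
Reactants: 12 rac-(3S,4R,5R)-5-[4-(benzyloxy)-3,5-dimethoxyphenyl]-3,4-dimethyltetrahydrofuran-2-ol; 13 2,6-dimethoxyphenol
Product: 15 rac-4-[(2S,3S,4R,5R)-5-[4-(benzyloxy)-3,5-dimethoxyphenyl]-3,4-dimethyltetrahydrofuran-2-yl]-2,6-dimethoxyphenol, via oxocarbenium ion 14 (not isolated)
Conditions: BF3·OEt2, CH2Cl2, −78 → −20 °C
Reagents that add atoms: none
Why: BF3·OEt2 ionises the lactol to the oxocarbenium ion 14, which is attacked in a Friedel–Crafts alkylation by the carbon of 13 para to the hydroxyl (both ortho positions carry methoxy groups). The arene should approach the face of C2 opposite the adjacent C3 methyl, so the new aryl group ends up trans to that methyl and cis to the C5 aryl, which is also the more stable arrangement; low temperature limits ionisation of the benzylic ring C–O bonds.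

Step 8
Reactants: 15 rac-4-[(2S,3S,4R,5R)-5-[4-(benzyloxy)-3,5-dimethoxyphenyl]-3,4-dimethyltetrahydrofuran-2-yl]-2,6-dimethoxyphenol
Product: 16 Fragransin B1, meso-4,4'-[(2R,3R,4S,5S)-3,4-dimethyltetrahydrofuran-2,5-diyl]bis(2,6-dimethoxyphenol)
Conditions: H2 (1 atm), Pd/C, EtOAc, rt
Reagents that add atoms: none
Why: Hydrogenolysis of the benzyl aryl ether over Pd/C should be much faster than cleavage of the hindered secondary benzylic C–O bonds of the ring; removal of the benzyl group restores the mirror plane, so both enantiomers of 15 give the same meso product.

## Compound list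

1 | syringaldehyde (4-hydroxy-3,5-dimethoxybenzaldehyde) | COc1cc(C=O)cc(OC)c1O | starting material
2 | 4-(benzyloxy)-3,5-dimethoxybenzaldehyde | COc1cc(C=O)cc(OC)c1OCc1ccccc1 | intermediate
3 | ethyl propiolate | C#CC(=O)OCC | starting material
4 | ethyl lithiopropiolate (formed in the flask, not isolated) | [Li]C#CC(=O)OCC | intermediate
5 | rac-ethyl 4-[4-(benzyloxy)-3,5-dimethoxyphenyl]-4-hydroxybut-2-ynoate (racemate, one enantiomer drawn) | CCOC(=O)C#C[C@@H](O)c1cc(OC)c(OCc2ccccc2)c(OC)c1 | intermediate
6 | rac-ethyl (Z)-4-[4-(benzyloxy)-3,5-dimethoxyphenyl]-4-hydroxybut-2-enoate (formed in the flask, not isolated) | CCOC(=O)/C=C\[C@@H](O)c1cc(OC)c(OCc2ccccc2)c(OC)c1 | intermediate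
7 | rac-5-[4-(benzyloxy)-3,5-dimethoxyphenyl]furan-2(5H)-one (racemate, 5R drawn) | O=C1O[C@@H](c2cc(OC)c(OCc3ccccc3)c(OC)c2)C=C1 | intermediate
8 | chloromethyl trimethylsilylmethyl sulfide | C[Si](C)(C)CSCCl | starting material
9 | parent thiocarbonyl ylide, thioformaldehyde S-methylide (formed in the flask, not isolated) | C=[S+][CH2-] | intermediate
10 | rac-(3R,3aR,6aS)-3-[4-(benzyloxy)-3,5-dimethoxyphenyl]-3a,4,6,6a-tetrahydro-1H,3H-thieno[3,4-c]furan-1-one (cis-fused, aryl trans to the thiolane) | O=C1O[C@@H](c2cc(OC)c(OCc3ccccc3)c(OC)c2)[C@@H]2CSC[C@H]12 | intermediate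
11 | rac-(3S,4R,5R)-5-[4-(benzyloxy)-3,5-dimethoxyphenyl]-3,4-dimethyldihydrofuran-2(3H)-one (methyls cis, both trans to aryl) | O=C1O[C@@H](c2cc(OC)c(OCc3ccccc3)c(OC)c2)[C@H](C)[C@@H]1C | intermediate
12 | rac-(3S,4R,5R)-5-[4-(benzyloxy)-3,5-dimethoxyphenyl]-3,4-dimethyltetrahydrofuran-2-ol (both anomers) | OC1O[C@@H](c2cc(OC)c(OCc3ccccc3)c(OC)c2)[C@H](C)[C@@H]1C | intermediate
13 | 2,6-dimethoxyphenol | COc1cccc(OC)c1O | starting material
14 | cyclic oxocarbenium ion from 12 by loss of the anomeric hydroxyl, C3–C5 configuration of 12 retained (formed in the flask, not isolated) | C1=[O+][C@@H](c2cc(OC)c(OCc3ccccc3)c(OC)c2)[C@H](C)[C@@H]1C | intermediate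
15 | rac-4-[(2S,3S,4R,5R)-5-[4-(benzyloxy)-3,5-dimethoxyphenyl]-3,4-dimethyltetrahydrofuran-2-yl]-2,6-dimethoxyphenol | COc1cc([C@H]2O[C@@H](c3cc(OC)c(OCc4ccccc4)c(OC)c3)[C@H](C)[C@@H]2C)cc(OC)c1O | intermediate
16 | Fragransin B1, meso-4,4'-[(2R,3R,4S,5S)-3,4-dimethyltetrahydrofuran-2,5-diyl]bis(2,6-dimethoxyphenol) | COc1cc([C@H]2O[C@@H](c3cc(OC)c(O)c(OC)c3)[C@H](C)[C@@H]2C)cc(OC)c1O | target

## Step count and risk

Total step count: 8. Longest linear sequence: 8 steps, from 1 to 16; compounds 3, 8 and 13 are purchased.

**Step 4 (key step).**
- What may go wrong: fluoride acting as a base and removing the acidic benzylic γ-hydrogen of 7, which isomerises or consumes the dipolarophile; self-reaction of the ylide outrunning cycloaddition, so that conversion stalls; incomplete shielding of one face by the aryl group, giving some addition syn to it.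
- Fallback: give up the sulfur dipole and introduce the methyls one at a time. The detour sets out from 7 and rejoins at 11.
 - Conjugate addition of Me2CuLi (Me3SiCl, THF, −78 °C) anti to the aryl group should give rac-(4R,5R)-5-[4-(benzyloxy)-3,5-dimethoxyphenyl]-4-methyldihydrofuran-2(3H)-one F1.
 - Enolate methylation (LiN(i-Pr)2, then MeI, −78 °C) anti to the C4 methyl should give the all-trans lactone rac-(3R,4R,5R)-5-[4-(benzyloxy)-3,5-dimethoxyphenyl]-3,4-dimethyldihydrofuran-2(3H)-one F2.
 - A second deprotonation and kinetic protonation with a hindered phenol from the face away from the C4 methyl should invert C3 and give 11.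
 - The price is two more steps and a cis selectivity that rests on a protonation instead of a concerted addition.

**Step 7.**
- What may go wrong: attack at the carbon of 13 that is ortho and para to the methoxy groups instead of para to the hydroxyl, or O-alkylation of the phenol; ionisation of the benzylic C5–O bond by the Lewis acid, with epimerisation or closure of the opened cation onto an aryl ring to an aryltetralin.
- Fallback: fix the site on the arene by using an aryl–metal reagent. The detour sets out from 12 and rejoins at 16.
 - Exchange of the anomeric hydroxyl for a sulfone (PhSO2H, CaCl2, CH2Cl2) gives rac-(3S,4R,5R)-5-[4-(benzyloxy)-3,5-dimethoxyphenyl]-3,4-dimethyl-2-(phenylsulfonyl)tetrahydrofuran F3.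
 - 2-(Benzyloxy)-5-bromo-1,3-dimethoxybenzene F4 is converted with Mg into (4-benzyloxy-3,5-dimethoxyphenyl)magnesium bromide F5, which is transmetalated with ZnBr2 and combined with F3 (THF, rt).
 - Zinc-assisted loss of sulfinate and aryl transfer trans to the C3 methyl should give the meso bis(benzyl ether) of Fragransin B1 F6 (the same compound as A4).
 - Hydrogenolysis of both benzyl ethers (H2, Pd/C) then gives 16.

**Step 5.**
- What may go wrong: reduction of the lactone by borohydride; incomplete C–S cleavage that stops at a thiol; partial loss of the benzyl ether or of the benzylic lactone C–O bond on the nickel surface.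
- Fallback: postpone the desulfurisation until no lactone is left. The detour sets out from 10 and rejoins at 15.
 - Reduction of 10 with i-Bu2AlH (CH2Cl2, −78 °C) gives the lactol rac-(3R,3aR,6aS)-3-[4-(benzyloxy)-3,5-dimethoxyphenyl]-3a,4,6,6a-tetrahydro-1H,3H-thieno[3,4-c]furan-1-ol F7.
 - Arylation with 13 and BF3·OEt2 should give rac-4-[3-[4-(benzyloxy)-3,5-dimethoxyphenyl]-3a,4,6,6a-tetrahydro-1H,3H-thieno[3,4-c]furan-1-yl]-2,6-dimethoxyphenol F8, with both aryl groups trans to the cis-fused thiolane. The arene adds to the convex face of the bicyclic oxocarbenium ion.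
 - Desulfurisation with acetone-deactivated Raney Ni (THF/EtOH, rt) gives 15.

**Step 3.**
- What may go wrong: over-reduction of the alkene or hydrogenolysis of the activated carbinol C–O bond on palladium; slow lactonisation that allows acid-induced ionisation of the electron-rich benzylic alcohol.
- Fallback: build the butenolide by metathesis. The detour sets out from 2 and rejoins at 7.
 - Addition of vinylmagnesium bromide (THF, 0 °C) gives rac-1-[4-(benzyloxy)-3,5-dimethoxyphenyl]prop-2-en-1-ol F9.
 - Acylation with acryloyl chloride (Et3N, CH2Cl2, 0 °C) gives rac-1-[4-(benzyloxy)-3,5-dimethoxyphenyl]prop-2-en-1-yl acrylate F10.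
 - Ring-closing metathesis with the second-generation Grubbs catalyst (H2IMes)(PCy3)Cl2Ru=CHPh (CH2Cl2, reflux) closes 7 with loss of ethylene.

**Step 8.**
- What may go wrong: competing hydrogenolysis of a benzylic C–O bond of the ring, which opens the tetrahydrofuran.
- Fallback: cleave the benzyl ether heterolytically, without hydrogen. The fallback sets out from 15 and gives 16 directly.
 - BCl3 with pentamethylbenzene as cation scavenger (CH2Cl2, −78 °C) is used, so that no reductive C–O cleavage is possible.
 - No new compound is made.

## Further compounds

F1 | step 4 | rac-(4R,5R)-5-[4-(benzyloxy)-3,5-dimethoxyphenyl]-4-methyldihydrofuran-2(3H)-one | O=C1O[C@@H](c2cc(OC)c(OCc3ccccc3)c(OC)c2)[C@H](C)C1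
F2 | step 4 | rac-(3R,4R,5R)-5-[4-(benzyloxy)-3,5-dimethoxyphenyl]-3,4-dimethyldihydrofuran-2(3H)-one | O=C1O[C@@H](c2cc(OC)c(OCc3ccccc3)c(OC)c2)[C@H](C)[C@H]1C
F3 | step 7 | rac-(3S,4R,5R)-5-[4-(benzyloxy)-3,5-dimethoxyphenyl]-3,4-dimethyl-2-(phenylsulfonyl)tetrahydrofuran (both anomers) | O=S(=O)(c1ccccc1)C1O[C@@H](c2cc(OC)c(OCc3ccccc3)c(OC)c2)[C@H](C)[C@@H]1C
F4 | step 7 | 2-(benzyloxy)-5-bromo-1,3-dimethoxybenzene | COc1cc(Br)cc(OC)c1OCc1ccccc1
F5 | step 7 | (4-benzyloxy-3,5-dimethoxyphenyl)magnesium bromide | COc1cc([Mg]Br)cc(OC)c1OCc1ccccc1
F6 | step 7 | Fragransin B1 bis(benzyl ether), meso | COc1cc([C@H]2O[C@@H](c3cc(OC)c(OCc4ccccc4)c(OC)c3)[C@H](C)[C@@H]2C)cc(OC)c1OCc1ccccc1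
F7 | step 5 | rac-(3R,3aR,6aS)-3-[4-(benzyloxy)-3,5-dimethoxyphenyl]-3a,4,6,6a-tetrahydro-1H,3H-thieno[3,4-c]furan-1-ol (both anomers) | OC1O[C@@H](c2cc(OC)c(OCc3ccccc3)c(OC)c2)[C@@H]2CSC[C@H]12
F8 | step 5 | rac-4-[3-[4-(benzyloxy)-3,5-dimethoxyphenyl]-3a,4,6,6a-tetrahydro-1H,3H-thieno[3,4-c]furan-1-yl]-2,6-dimethoxyphenol (cis-fused, both aryl groups trans to the thiolane) | COc1cc([C@H]2O[C@@H](c3cc(OC)c(OCc4ccccc4)c(OC)c3)[C@@H]3CSC[C@H]23)cc(OC)c1O
F9 | step 3 | rac-1-[4-(benzyloxy)-3,5-dimethoxyphenyl]prop-2-en-1-ol | C=C[C@@H](O)c1cc(OC)c(OCc2ccccc2)c(OC)c1
F10 | step 3 | rac-1-[4-(benzyloxy)-3,5-dimethoxyphenyl]prop-2-en-1-yl acrylate | C=CC(=O)O[C@H](C=C)c1cc(OC)c(OCc2ccccc2)c(OC)c1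
F0 | step 8 | none | none
A1 | alternative 1 | trans-2,5-bis[4-(benzyloxy)-3,5-dimethoxyphenyl]-3,4-dimethyl-2,3-dihydrofuran | COc1cc([C@H]2OC(c3cc(OC)c(OCc4ccccc4)c(OC)c3)=C(C)[C@@H]2C)cc(OC)c1OCc1ccccc1
A2 | alternative 1 | (E)-1-[4-(benzyloxy)-3,5-dimethoxyphenyl]-2-methylbut-2-en-1-one | C/C=C(\C)C(=O)c1cc(OC)c(OCc2ccccc2)c(OC)c1
A3 | alternative 1 | 1-[4-(benzyloxy)-3,5-dimethoxybenzyl]tetrahydrothiophenium bromide | COc1cc(C[S+]2CCCC2)cc(OC)c1OCc1ccccc1.[Br-]
A4 | alternative 2 | Fragransin B1 bis(benzyl ether), meso | COc1cc([C@H]2O[C@@H](c3cc(OC)c(OCc4ccccc4)c(OC)c3)[C@H](C)[C@@H]2C)cc(OC)c1OCc1ccccc1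
A5 | alternative 2 | meso-(2R,3R,4S,5S)-3,4-dimethyltetrahydrofuran-2,5-dicarboxylic acid | OC(=O)[C@H]1O[C@@H](C(=O)O)[C@H](C)[C@@H]1C
A6 | alternative 2 | exo,exo-5,6-dimethyl-7-oxabicyclo[2.2.1]hept-2-ene (meso) | C1=C[C@H]2O[C@@H]1[C@H](C)[C@@H]2C
A7 | alternative 2 | 2-(benzyloxy)-5-bromo-1,3-dimethoxybenzene | COc1cc(Br)cc(OC)c1OCc1ccccc1
A8 | alternative 3 | ethyl trans-2,5-bis[4-(benzyloxy)-3,5-dimethoxyphenyl]-4-methyl-4,5-dihydrofuran-3-carboxylate | CCOC(=O)C1=C(c2cc(OC)c(OCc3ccccc3)c(OC)c2)O[C@@H](c2cc(OC)c(OCc3ccccc3)c(OC)c2)[C@@H]1C
A9 | alternative 3 | ethyl 3-[4-(benzyloxy)-3,5-dimethoxyphenyl]-3-oxopropanoate | CCOC(=O)CC(=O)c1cc(OC)c(OCc2ccccc2)c(OC)c1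
A10 | alternative 3 | (E)-2-(benzyloxy)-1,3-dimethoxy-5-(prop-1-enyl)benzene | C/C=C/c1cc(OC)c(OCc2ccccc2)c(OC)c1
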